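## Analysis of the target

The target is a 3→8''-linked flavanone–flavone dimer: a naringenin-type unit (ring A = the phloroglucinol ring C4a–C8a, ring C = O1–C2–C3–C4, ring B = the 4-hydroxyphenyl group on C2) is bonded through C3 to C8'' of an apigenin unit, whose O7'' carries a sulfate monoester. There are two stereocentres, C2 (R) and C3 (S), adjacent in ring C, with the two aryl groups trans. The flavanone is the fragile part: base opens ring C by retro-oxa-Michael reaction to a chalcone, and C3–H is alpha to C4=O, so once the ketone exists both centres can be lost; the trans arrangement would return, the absolute configuration would not. The aryl sulfate is acid-labile and very polar, and it sits on one of six phenolic oxygens, so O7'' has to be told apart from O4''' and from the three flavanone phenols. The hard bond is C3–C8'', which joins a secondary sp3 carbon to an arene carbon flanked by O1'' and O7'' and has to be made with defined absolute configuration at two neighbouring carbons. The strategy rests on ring C read as a chroman fused to ring A: O1–C2 and C3–C4 lie on either side of the C2/C3 pair, and cutting both leaves an ortho-quinone methide built from C4, C4a, C8a and O1 and an E-alkene C2=C3 that carries ring B and the flavone. C4 is therefore a methylene group at first, and the carbonyl is added later by benzylic oxidation, which O1, O5 and O7 on ring A make selective.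

## Retrosynthetic reasoning

19 to 18. The five O–benzyl bonds are cut last. Benzyl ethers on every phenol that stays free come off together by neutral hydrogenolysis, which spares the sulfate and exposes the flavanone to neither acid nor base.

18 to 16 through 17. The C4 carbonyl is taken back to CH2 in two oxidation stages. A flavan has no enolisable centre and cannot ring-open, so every step that needs base can be done before the ketone exists, and ring C becomes open to cycloaddition. The forward reaction must oxidise C4–H in preference to C2–H; the three oxygens conjugated with C4 through ring A provide this.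

16 to 14 through 15. The S–O bond at O7'' is cut and the oxygen is traced back to a pivalate, the only acyl group in 14. Its removal by alkoxide at the flavan stage leaves one free hydroxyl, so sulfation needs no selectivity.

14 to 9 and 12 through 13. O1–C2 and C3–C4 are cut together. These two bonds flank both stereocentres, so one step makes ring C, the C3–C4 bond and both centres. Cuts at C2–C3 or C4–C4a would leave open-chain precursors whose centres must be set separately. The fragments are of similar size: the stilbene 9 and the salicyl alcohol 12, which loses water to the quinone methide 13. The forward step has to control regiochemistry (C4 to the flavone-bearing carbon, O1 to the carbon bearing ring B), the trans relation (given by the E-alkene) and the absolute sense (given by a chiral Brønsted acid).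

9 to 6 and 8. The bond between C8 of the flavone and the alkene carbon is cut. A Heck coupling forms it with E geometry from the aryl iodide 6 and the styrene 8, and C8 of a 5,7-dioxygenated flavone is the position that iodinates most readily.

6 back to 1 through 5, 4, 3 and 2. Iodination at C8 needs ether oxygens on O5 and O7, whereas the cycloaddition needs an acyl group on O7. O7 therefore carries an acetal during iodination and the pivalate afterwards. O7 is told apart from O4' by its higher acidity in the first step, and O5 by its hydrogen bond to C4=O.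

8 to 7, and 12 to 10 through 11. The styrene comes from aldehyde 7 by methylenation. The salicyl alcohol comes from 10 by two O-benzylations, which leave the chelated hydroxyl that becomes O1, and reduction of the formyl group that becomes C4.

## Alternatives that were turned down

Alternative 1: Ring C is made before ring A exists, as a 2,3-dihydro-4H-pyran-4-one, by cutting C2–C3 and O1–C8a. In the forward step aldehyde 7 and the 1-methoxy-3-siloxy diene A1, which carries the protected flavone on its terminal carbon, would combine under Ti(OiPr)4 with one antipode of BINOL; loss of the methoxy group gives dihydropyranone A2.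
- For: catalytic asymmetric additions of aryl aldehydes to siloxy dienes are very well documented, so on precedent for the enantioselective step this alternative is stronger than the chosen one. The C4 carbonyl is present from the start.
- Against: the diene terminus that must bond to the aldehyde carbon carries a di-ortho-substituted flavone, so the addition is hindered. The cis/trans outcome of an aldol-type pathway is not fixed by the diene, although C3 could later be equilibrated. The flavone carbonyl and the acetal oxygens compete for titanium.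
- Decisive point: ring A with its two oxygens would still have to be annulated onto the C4a=C8a enone of A2 in several steps, with C3 enolisable and the β-alkoxy enone open to ring cleavage throughout.
- Comparison: the chosen route gives up some precedent for enantiocontrol and gains a complete ring A in the bond-forming step and a much shorter, convergent sequence.

Alternative 2: Ring C is closed last at C4–C4a. The acid A3 would be turned into its chloride and cyclised with SnCl4 onto the 3,5-dibenzyloxyphenoxy ring to give A4.
- For: the flavanone oxidation level is delivered directly, which is stronger than the chosen route's late C4 oxidation. The phenoxy ring is symmetric, so there is no regiochemical question, and intramolecular acylation of phloroglucinol ethers is dependable.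
- Against: both stereocentres must already exist in open-chain A3. That needs a C–O bond, with defined configuration, between a phenol and a benzylic carbon that ionises easily. The carbonate on O4' is there to tame this and adds a third kind of protecting group beside the allyl ether on O7''.
- Against: in the acid chloride the α-hydrogen is benzylic and next to the acyl group, so ketene formation or β-elimination of the aryloxy group can erase one or both centres. SnCl4 can also strip benzyl ethers next to carbonyl groups and the carbonate.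
- Comparison: the chosen route sets ring and centres in one step from an alkene of secure geometry and pays for it with the C4 oxidation.

Alternative 3: The pyranone of the flavone is closed last at C4''–C4a''. The flavanone would be complete and carry on C3 a phloroglucinol ring whose O1'' bears a (Z)-β-aryloxycinnamic acid, A5. Trifluoroacetic anhydride would activate the acid, which acylates the only free ortho carbon and gives A6.
- For: there is no regiochemical doubt, and no C8 functionalisation of a preformed flavone is needed (no iodination, no Heck coupling), where it is at least as good as the chosen route. The C4 ketone is present.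
- Against: the central problem is untouched. The C3–aryl bond and both stereocentres must already be in A5, so a separate asymmetric synthesis of a 3-arylflavanone is needed first.
- Against: the phloroglucinol stub needs three different oxygen substituents, and the Z geometry of the aryloxycinnamate must be secured.
- Against: the strongly acidic acylation medium meets a finished flavanone whose C2–O1 bond is a benzylic ether para to an oxygen of ring B and whose C3 enolises. The acetate on O7'' would then have to be removed by base from a flavanone, the situation the chosen route avoids.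
- Comparison: the chosen strategy is the only one of the four in which the key step itself makes the C3–C8''-bearing ring and both centres.

Key step: step 10

Remark 1: the facial preference that one antipode of the phosphoric acid imposes on this pair of reactants cannot be derived with confidence; the (R)-acid is written, and the (S)-acid is taken instead if 14 proves to be the mirror image.

Remark 2: the sulfate monoesters 16 to 19 are drawn and counted as neutral hydrogen sulfates, as the target is; at the bench they would be carried as tetrabutylammonium salts (ion-pair extraction) and the proton restored by cation exchange after the last step.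

## Route

Step 1
Reactants: 1 apigenin (5,7-dihydroxy-2-(4-hydroxyphenyl)-4H-chromen-4-one)
Product: 2 7-O-(methoxymethyl)apigenin (5-hydroxy-2-(4-hydroxyphenyl)-7-(methoxymethoxy)-4H-chromen-4-one)
Conditions: MeOCH2Cl (1.0 equiv), K2CO3 (1.0 equiv), DMF, 0 °C
Reagents that add atoms: chloromethyl methyl ether, COCCl
Why: Williamson-type O-alkylation; the 7-OH, para to the pyranone carbonyl, is the most acidic phenol of 1 and the 5-OH is locked in a hydrogen bond to C4=O, so one equivalent of weak base and of the chloride should alkylate O7 first, with unreacted 1 and bis-ether separable.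

Step 2
Reactants: 2 7-O-(methoxymethyl)apigenin
Product: 3 5-(benzyloxy)-2-[4-(benzyloxy)phenyl]-7-(methoxymethoxy)-4H-chromen-4-one
Conditions: BnBr (3 equiv), K2CO3 (4 equiv), DMF, 70 °C
Reagents that add atoms: benzyl bromide, BrCc1ccccc1
Why: Williamson ether synthesis; the 4'-phenoxide reacts readily, the chelated 5-OH needs heat and excess reagent, and the acetal is stable to base.

Step 3
Reactants: 3 5,4'-di-O-benzyl-7-O-(methoxymethyl)apigenin
Product: 4 5-(benzyloxy)-2-[4-(benzyloxy)phenyl]-8-iodo-7-(methoxymethoxy)-4H-chromen-4-one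
Conditions: N-iodosuccinimide (1.1 equiv), CF3CO2H (10 mol %), MeCN/CH2Cl2, 0 °C to rt, dark
Reagents that add atoms: N-iodosuccinimide, O=C1CCC(=O)N1I
Why: Electrophilic aromatic iodination; in 5,7-di-O-alkylflavones C8, para to O5 and between O1 and O7, is the most nucleophilic carbon, while ring B and C3 are deactivated by the enone.

Step 4
Reactants: 4 8-iodo-5,4'-di-O-benzyl-7-O-(methoxymethyl)apigenin
Product: 5 5-(benzyloxy)-2-[4-(benzyloxy)phenyl]-7-hydroxy-8-iodo-4H-chromen-4-one
Conditions: HCl (2 M), MeOH/THF, rt
Reagents that add atoms: none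
Why: Acid-catalysed acetal cleavage by transacetalisation to methanol; benzyl ethers, the flavone and the aryl iodide are stable to dilute HCl at room temperature.

Step 5
Reactants: 5 8-iodo-5,4'-di-O-benzylapigenin
Product: 6 5-(benzyloxy)-2-[4-(benzyloxy)phenyl]-8-iodo-4-oxo-4H-chromen-7-yl pivalate
Conditions: pivaloyl chloride (1.5 equiv), Et3N (2 equiv), DMAP (10 mol %), CH2Cl2, 0 °C to rt
Reagents that add atoms: pivaloyl chloride, CC(C)(C)C(=O)Cl
Why: DMAP-catalysed O-acylation of the only free phenol; the bulky, electron-poor ester on O7 is wanted for step 10 and is later removable by methoxide.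

Step 6
Reactants: 7 4-(benzyloxy)benzaldehyde
Product: 8 4-benzyloxystyrene (1-(benzyloxy)-4-ethenylbenzene)
Conditions: Ph3PCH3Br (1.3 equiv), KOtBu (1.25 equiv), THF, 0 °C to rt
Reagents that add atoms: methyltriphenylphosphonium bromide, C[P+](c1ccccc1)(c1ccccc1)c1ccccc1.[Br-]
Why: Wittig methylenation of an aromatic aldehyde with the non-stabilised ylide; no stereochemistry is involved.

Step 7
Reactants: 6 8-iodo-5,4'-di-O-benzylapigenin 7-pivalate; 8 4-benzyloxystyrene
Product: 9 5-(benzyloxy)-2-[4-(benzyloxy)phenyl]-8-{(E)-2-[4-(benzyloxy)phenyl]ethenyl}-4-oxo-4H-chromen-7-yl pivalate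
Conditions: Pd(OAc)2 (5 mol %), P(o-tol)3 (15 mol %), Et3N (3 equiv), DMF, 100 °C
Reagents that add atoms: none
Why: Heck reaction; oxidative addition of the aryl iodide to zerovalent palladium, syn insertion of the styrene at its terminal carbon and syn β-hydride elimination should give the E-stilbene, and the tertiary amine in dry DMF leaves the pivalate intact.

Step 8
Reactants: 10 2,4,6-trihydroxybenzaldehyde
Product: 11 2,4-bis(benzyloxy)-6-hydroxybenzaldehyde
Conditions: BnBr (2.05 equiv), K2CO3 (2.1 equiv), DMF, 0 °C to rt
Reagents that add atoms: benzyl bromide, BrCc1ccccc1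
Why: Williamson etherification; the 4-OH and one 2-OH are alkylated, and the last hydroxyl is held by a hydrogen bond to the formyl group and reacts last, so two equivalents should stop at 11.

Step 9
Reactants: 11 2,4-bis(benzyloxy)-6-hydroxybenzaldehyde
Product: 12 3,5-bis(benzyloxy)-2-(hydroxymethyl)phenol
Conditions: NaBH4 (1.0 equiv), THF/EtOH, 0 °C, 30 min; pH 7 phosphate buffer
Reagents that add atoms: none
Why: Hydride reduction of a salicylaldehyde; short time at 0 °C and a neutral work-up are chosen because the electron-rich product ionises easily, and it is used at once without chromatography.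

Step 10
Reactants: 9 (E)-stilbene pivalate; 12 3,5-bis(benzyloxy)-2-(hydroxymethyl)phenol
Product: 14 8-{(2R,3S)-5,7-bis(benzyloxy)-2-[4-(benzyloxy)phenyl]chroman-3-yl}-5-(benzyloxy)-2-[4-(benzyloxy)phenyl]-4-oxo-4H-chromen-7-yl pivalate, via ortho-quinone methide 13 (not isolated)
Conditions: (R)-3,3'-bis(2,4,6-triisopropylphenyl)-1,1'-binaphthyl-2,2'-diyl hydrogen phosphate (10 mol %), 5 Å MS, ClCH2CH2Cl, 25 °C, 12 (2.5 equiv) added over 12 h
Reagents that add atoms: none
Why: The acid dehydrates 12 to 13, which stays hydrogen-bonded to the chiral phosphate or ion-paired with it as the 2-hydroxybenzyl cation. This electron-poor oxadiene (C4, C4a, C8a, O1) adds across the E-alkene of 9 in an inverse-electron-demand hetero-Diels–Alder reaction: the methylene carbon bonds to the alkene carbon that carries the flavone (C3–C4), and the positive charge developing on the other carbon, stabilised by the coplanar 4-benzyloxyphenyl group, is taken up by the carbonyl oxygen (O1–C2). The closest known reaction type is the Brønsted-acid-catalysed [4+2] cycloaddition of ortho-quinone methides generated from ortho-hydroxybenzyl alcohols with styrenes and β-substituted styrenes to give chromans. Ring C closes as a six-membered ring by this [4+2] addition; in the stepwise limit the second bond forms by 6-exo-trig capture of the benzylic cation by the phenol oxygen. The trans relation of C2 and C3 follows from suprafacial addition to the E-alkene, and a stepwise path should also end in the diequatorial trans product. The absolute configuration (2R,3S) is set by the phosphate, whose 3,3'-aryl groups shield one face of the bound quinone methide. Regioselectivity is needed and comes from the donor 4-benzyloxyphenyl end against the flavone end, whose 7-pivalate is a poor donor and twists the flavone ring out of conjugation with the alkene; chemoselectivity against the flavone C2=C3 bond comes from its being an electron-poor enone that does not react with an electron-poor diene. Slow addition of 12 keeps 13 dilute so that addition to 9 can compete with self-condensation.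

Step 11
Reactants: 14 (2R,3S)-flavan pivalate
Product: 15 8-{(2R,3S)-5,7-bis(benzyloxy)-2-[4-(benzyloxy)phenyl]chroman-3-yl}-5-(benzyloxy)-2-[4-(benzyloxy)phenyl]-7-hydroxy-4H-chromen-4-one
Conditions: NaOMe (1.5 equiv), MeOH/THF (1:1), rt; AcOH
Reagents that add atoms: none
Why: Base-mediated methanolysis of the aryl pivalate; the flavan has no enolisable stereocentre, so methoxide cannot touch C2 or C3, and the flavone tolerates methoxide at room temperature.

Step 12
Reactants: 15 (2R,3S)-flavan 7''-phenol
Product: 16 8-{(2R,3S)-5,7-bis(benzyloxy)-2-[4-(benzyloxy)phenyl]chroman-3-yl}-5-(benzyloxy)-2-[4-(benzyloxy)phenyl]-4-oxo-4H-chromen-7-yl hydrogen sulfate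
Conditions: SO3·pyridine (5 equiv), pyridine, 40 °C
Reagents that add atoms: sulfur trioxide–pyridine complex, [O-]S(=O)(=O)[n+]1ccccc1
Why: O-sulfation of a phenol with a sulfur trioxide–amine complex; O7'' is the only free hydroxyl, so no selectivity is required, and gentle warming makes up for the ortho substituent.

Step 13
Reactants: 16 (2R,3S)-flavan 7''-hydrogen sulfate
Product: 17 8-{(2R,3R,4RS)-5,7-bis(benzyloxy)-2-[4-(benzyloxy)phenyl]-4-hydroxychroman-3-yl}-5-(benzyloxy)-2-[4-(benzyloxy)phenyl]-4-oxo-4H-chromen-7-yl hydrogen sulfate (C4 epimers)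
Conditions: DDQ (1.3 equiv), CH2Cl2/pH 7 phosphate buffer (10:1), 0 °C to rt
Reagents that add atoms: water, O
Why: Benzylic C–H oxidation by DDQ (hydride abstraction, then capture of the cation by water), as in the C4 oxidation of 5,7-dialkoxyflavans; the C4 cation is stabilised by O1, O5 and O7 of ring A, far better than a cation at C2 with one para oxygen, and the new C4 centre, probably mainly trans to the C3 aryl group, is removed in step 14.

Step 14
Reactants: 17 flavan-4-ol hydrogen sulfate
Product: 18 8-{(2R,3S)-5,7-bis(benzyloxy)-2-[4-(benzyloxy)phenyl]-4-oxochroman-3-yl}-5-(benzyloxy)-2-[4-(benzyloxy)phenyl]-4-oxo-4H-chromen-7-yl hydrogen sulfate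
Conditions: Pr4N[RuO4] (10 mol %), N-methylmorpholine N-oxide (2 equiv), 4 Å MS, CH2Cl2, rt
Reagents that add atoms: none
Why: Ley–Griffith oxidation of a secondary benzylic alcohol under neutral conditions; both C4 epimers converge on one ketone, and with no strong base or acid present C2 and C3 should keep the trans configuration, which is also the thermodynamic one.

Step 15
Reactants: 18 penta-O-benzyl flavanone–flavone hydrogen sulfate
Product: 19 8-[(2R,3S)-5,7-dihydroxy-2-(4-hydroxyphenyl)-4-oxochroman-3-yl]-5-hydroxy-2-(4-hydroxyphenyl)-4-oxo-4H-chromen-7-yl hydrogen sulfate (CNP0271389.1)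
Conditions: H2 (1 atm), Pd/C (10 wt % Pd), THF/MeOH, rt; then cation-exchange resin (H+ form), 0 °C
Reagents that add atoms: none
Why: Hydrogenolysis of five benzyl aryl ethers over palladium; aryl sulfates, the flavone double bond and the aryl ketone should survive at 1 atm and room temperature if the reaction is stopped at complete debenzylation.

## Compound list

1 | apigenin | O=c1cc(-c2ccc(O)cc2)oc2cc(O)cc(O)c12 | starting material
2 | 5-hydroxy-2-(4-hydroxyphenyl)-7-(methoxymethoxy)-4H-chromen-4-one | O=c1cc(-c2ccc(O)cc2)oc2cc(OCOC)cc(O)c12 | intermediate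
3 | 5-(benzyloxy)-2-[4-(benzyloxy)phenyl]-7-(methoxymethoxy)-4H-chromen-4-one | O=c1cc(-c2ccc(OCc3ccccc3)cc2)oc2cc(OCOC)cc(OCc3ccccc3)c12 | intermediate
4 | 5-(benzyloxy)-2-[4-(benzyloxy)phenyl]-8-iodo-7-(methoxymethoxy)-4H-chromen-4-one | O=c1cc(-c2ccc(OCc3ccccc3)cc2)oc2c(I)c(OCOC)cc(OCc3ccccc3)c12 | intermediate
5 | 5-(benzyloxy)-2-[4-(benzyloxy)phenyl]-7-hydroxy-8-iodo-4H-chromen-4-one | O=c1cc(-c2ccc(OCc3ccccc3)cc2)oc2c(I)c(O)cc(OCc3ccccc3)c12 | intermediate
6 | 5-(benzyloxy)-2-[4-(benzyloxy)phenyl]-8-iodo-4-oxo-4H-chromen-7-yl pivalate | CC(C)(C)C(=O)Oc1cc(OCc2ccccc2)c2c(=O)cc(-c3ccc(OCc4ccccc4)cc3)oc2c1I | intermediate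
7 | 4-(benzyloxy)benzaldehyde | O=Cc1ccc(OCc2ccccc2)cc1 | starting material
8 | 4-benzyloxystyrene | C=Cc1ccc(OCc2ccccc2)cc1 | intermediate
9 | 5-(benzyloxy)-2-[4-(benzyloxy)phenyl]-8-{(E)-2-[4-(benzyloxy)phenyl]ethenyl}-4-oxo-4H-chromen-7-yl pivalate | CC(C)(C)C(=O)Oc1cc(OCc2ccccc2)c2c(=O)cc(-c3ccc(OCc4ccccc4)cc3)oc2c1/C=C/c1ccc(OCc2ccccc2)cc1 | intermediate
10 | 2,4,6-trihydroxybenzaldehyde | O=Cc1c(O)cc(O)cc1O | starting material
11 | 2,4-bis(benzyloxy)-6-hydroxybenzaldehyde | O=Cc1c(O)cc(OCc2ccccc2)cc1OCc1ccccc1 | intermediate
12 | 3,5-bis(benzyloxy)-2-(hydroxymethyl)phenol | OCc1c(O)cc(OCc2ccccc2)cc1OCc1ccccc1 | intermediate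
13 | 3,5-bis(benzyloxy)-6-methylidenecyclohexa-2,4-dien-1-one (ortho-quinone methide) | C=C1C(=O)C=C(OCc2ccccc2)C=C1OCc1ccccc1 | intermediate (not isolated)
14 | 8-{(2R,3S)-5,7-bis(benzyloxy)-2-[4-(benzyloxy)phenyl]chroman-3-yl}-5-(benzyloxy)-2-[4-(benzyloxy)phenyl]-4-oxo-4H-chromen-7-yl pivalate (2,3-trans) | C1c2c(OCc3ccccc3)cc(OCc3ccccc3)cc2O[C@@H](c2ccc(OCc3ccccc3)cc2)[C@@H]1c1c(OC(=O)C(C)(C)C)cc(OCc2ccccc2)c2c(=O)cc(-c3ccc(OCc4ccccc4)cc3)oc12 | intermediate
15 | 8-{(2R,3S)-5,7-bis(benzyloxy)-2-[4-(benzyloxy)phenyl]chroman-3-yl}-5-(benzyloxy)-2-[4-(benzyloxy)phenyl]-7-hydroxy-4H-chromen-4-one | C1c2c(OCc3ccccc3)cc(OCc3ccccc3)cc2O[C@@H](c2ccc(OCc3ccccc3)cc2)[C@@H]1c1c(O)cc(OCc2ccccc2)c2c(=O)cc(-c3ccc(OCc4ccccc4)cc3)oc12 | intermediate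
16 | 8-{(2R,3S)-5,7-bis(benzyloxy)-2-[4-(benzyloxy)phenyl]chroman-3-yl}-5-(benzyloxy)-2-[4-(benzyloxy)phenyl]-4-oxo-4H-chromen-7-yl hydrogen sulfate | C1c2c(OCc3ccccc3)cc(OCc3ccccc3)cc2O[C@@H](c2ccc(OCc3ccccc3)cc2)[C@@H]1c1c(OS(=O)(=O)O)cc(OCc2ccccc2)c2c(=O)cc(-c3ccc(OCc4ccccc4)cc3)oc12 | intermediate
17 | 8-{(2R,3R,4RS)-5,7-bis(benzyloxy)-2-[4-(benzyloxy)phenyl]-4-hydroxychroman-3-yl}-5-(benzyloxy)-2-[4-(benzyloxy)phenyl]-4-oxo-4H-chromen-7-yl hydrogen sulfate (C4 epimers, C4 left undefined) | OC1c2c(OCc3ccccc3)cc(OCc3ccccc3)cc2O[C@@H](c2ccc(OCc3ccccc3)cc2)[C@@H]1c1c(OS(=O)(=O)O)cc(OCc2ccccc2)c2c(=O)cc(-c3ccc(OCc4ccccc4)cc3)oc12 | intermediate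
18 | 8-{(2R,3S)-5,7-bis(benzyloxy)-2-[4-(benzyloxy)phenyl]-4-oxochroman-3-yl}-5-(benzyloxy)-2-[4-(benzyloxy)phenyl]-4-oxo-4H-chromen-7-yl hydrogen sulfate | O=C1c2c(OCc3ccccc3)cc(OCc3ccccc3)cc2O[C@@H](c2ccc(OCc3ccccc3)cc2)[C@@H]1c1c(OS(=O)(=O)O)cc(OCc2ccccc2)c2c(=O)cc(-c3ccc(OCc4ccccc4)cc3)oc12 | intermediate
19 | 8-[(2R,3S)-5,7-dihydroxy-2-(4-hydroxyphenyl)-4-oxochroman-3-yl]-5-hydroxy-2-(4-hydroxyphenyl)-4-oxo-4H-chromen-7-yl hydrogen sulfate | O=C1c2c(O)cc(O)cc2O[C@@H](c2ccc(O)cc2)[C@@H]1c1c(OS(=O)(=O)O)cc(O)c2c(=O)cc(-c3ccc(O)cc3)oc12 | target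

## Step count and least certain steps

Total step count: 15. Longest linear sequence: 12 steps (steps 1 to 5, 7 and 10 to 15, from apigenin).

Step 10 (key step). What may go wrong:
- self-condensation of the quinone methide, which can alkylate the electron-rich ring of 12 or ring A of 14 faster than it adds to the hindered stilbene;
- insufficient facial discrimination by a catalyst that holds only the diene;
- partial reversal of regiochemistry if the flavone ring stabilises the cation better than expected.

Fallback, from 9 and 12 back to 14: catalyst control is given up. Heating 9 with 12 in o-xylene at 140 °C without acid generates 13 thermally and should give the trans adduct as the racemate, that is 14 together with the (2S,3R) antipode of 14 F1. Preparative HPLC on an amylose tris(3,5-dimethylphenylcarbamate) phase separates the two, and 14 re-enters the route at step 11.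

Step 13. What may go wrong: the C4 cation may lose the C3 proton instead of being captured by water. This elimination gives a 3-aryl-2H-chromene conjugated with the flavone, erases C3 and opens C2–H to further oxidation.

Fallback, from 11 and 9 to 18 (steps 9, 10 and 13 are replaced): the C4 oxygen is brought in with the diene partner.
- With HC(OMe)3 and the same phosphoric acid, 11 gives the dimethyl acetal 3,5-bis(benzyloxy)-2-(dimethoxymethyl)phenol F2.
- F2 loses methanol to the α-methoxy quinone methide 3,5-bis(benzyloxy)-6-(methoxymethylidene)cyclohexa-2,4-dien-1-one F3.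
- F3 adds to 9 as 13 does and gives the 4-methoxyflavan pivalate F4 (C4 epimers). This is the known acid-catalysed three-component chroman synthesis from a salicylaldehyde, an orthoformate and an aryl alkene. Enantiocontrol would have to be re-established; failing that, the antipodes are separated as in the fallback for step 10.
- NaOMe in MeOH/THF gives the 4-methoxyflavan phenol F5, and SO3·pyridine gives the 4-methoxyflavan hydrogen sulfate F6.
- DDQ in wet CH2Cl2 abstracts hydride from the doubly activated C4–H of F6, and the oxocarbenium ion is hydrolysed to 18. Should it lose the C3 proton, the enol ether hydrolyses to the same ketone with C3 returning to the trans arrangement.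

Step 9. What may go wrong: over-reduction and oligomerisation. Under the basic hydride conditions the product alkoxide or borate can expel the benzylic oxygen to give the quinone methide, which takes up hydride to the cresol. On isolation, traces of acid can trigger self-condensation.

Fallback, from 11 to 12: the phenol is kept masked during the reduction. TBSCl and imidazole in DMF give 2,4-bis(benzyloxy)-6-(tert-butyldimethylsilyloxy)benzaldehyde F7. NaBH4 reduces it to [2,4-bis(benzyloxy)-6-(tert-butyldimethylsilyloxy)phenyl]methanol F8, in which no phenoxide can expel the benzylic oxygen. Bu4NF buffered with AcOH at 0 °C frees the phenol just before use and gives 12.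

Step 1. What may go wrong: incomplete regioselectivity, with alkylation at O4' and bis-alkylation, because the acidity gap between the 7-OH and the 4'-OH is small.

Fallback, from 1 to 2: the 7-oxygen is singled out by selective deacylation.
- Ac2O in pyridine gives apigenin triacetate F9.
- PhSH and imidazole in N-methylpyrrolidone remove the 7-O-acetyl group, whose phenoxide is the best leaving group, and give 4',5-di-O-acetylapigenin F10.
- MeOCH2Cl and iPr2NEt give 4',5-di-O-acetyl-7-O-(methoxymethyl)apigenin F11.
- K2CO3 in MeOH removes both acetates and returns to 2.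

Step 7. What may go wrong: slow oxidative addition and insertion at the iodide flanked by O1 and the pivalate, with reductive loss of iodine or arylation at the internal alkene carbon.

Fallback, from 7 and 6 to 9: the alkene is made first and joined by Suzuki–Miyaura coupling. Lithiated bis(pinacolato)borylmethane (CH2(Bpin)2, lithium 2,2,6,6-tetramethylpiperidide, THF, −78 °C) converts 7 by boron–Wittig olefination into (E)-2-[4-(benzyloxy)phenyl]ethenylboronic acid pinacol ester F12. Coupling of F12 with 6 (Pd(PPh3)4, CsF, 1,2-dimethoxyethane, 80 °C; anhydrous fluoride spares the pivalate) gives 9.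

## Further compounds

F1 | step 10 | (2S,3R) antipode of 14, formed with 14 as the racemate | C1c2c(OCc3ccccc3)cc(OCc3ccccc3)cc2O[C@H](c2ccc(OCc3ccccc3)cc2)[C@H]1c1c(OC(=O)C(C)(C)C)cc(OCc2ccccc2)c2c(=O)cc(-c3ccc(OCc4ccccc4)cc3)oc12
F2 | step 13 | 3,5-bis(benzyloxy)-2-(dimethoxymethyl)phenol | COC(OC)c1c(O)cc(OCc2ccccc2)cc1OCc1ccccc1
F3 | step 13 | 3,5-bis(benzyloxy)-6-(methoxymethylidene)cyclohexa-2,4-dien-1-one | COC=C1C(=O)C=C(OCc2ccccc2)C=C1OCc1ccccc1
F4 | step 13 | 8-{(2R,3R,4RS)-5,7-bis(benzyloxy)-2-[4-(benzyloxy)phenyl]-4-methoxychroman-3-yl}-5-(benzyloxy)-2-[4-(benzyloxy)phenyl]-4-oxo-4H-chromen-7-yl pivalate | COC1c2c(OCc3ccccc3)cc(OCc3ccccc3)cc2O[C@@H](c2ccc(OCc3ccccc3)cc2)[C@@H]1c1c(OC(=O)C(C)(C)C)cc(OCc2ccccc2)c2c(=O)cc(-c3ccc(OCc4ccccc4)cc3)oc12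
F5 | step 13 | 8-{(2R,3R,4RS)-5,7-bis(benzyloxy)-2-[4-(benzyloxy)phenyl]-4-methoxychroman-3-yl}-5-(benzyloxy)-2-[4-(benzyloxy)phenyl]-7-hydroxy-4H-chromen-4-one | COC1c2c(OCc3ccccc3)cc(OCc3ccccc3)cc2O[C@@H](c2ccc(OCc3ccccc3)cc2)[C@@H]1c1c(O)cc(OCc2ccccc2)c2c(=O)cc(-c3ccc(OCc4ccccc4)cc3)oc12
F6 | step 13 | 8-{(2R,3R,4RS)-5,7-bis(benzyloxy)-2-[4-(benzyloxy)phenyl]-4-methoxychroman-3-yl}-5-(benzyloxy)-2-[4-(benzyloxy)phenyl]-4-oxo-4H-chromen-7-yl hydrogen sulfate | COC1c2c(OCc3ccccc3)cc(OCc3ccccc3)cc2O[C@@H](c2ccc(OCc3ccccc3)cc2)[C@@H]1c1c(OS(=O)(=O)O)cc(OCc2ccccc2)c2c(=O)cc(-c3ccc(OCc4ccccc4)cc3)oc12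
F7 | step 9 | 2,4-bis(benzyloxy)-6-(tert-butyldimethylsilyloxy)benzaldehyde | O=Cc1c(O[Si](C)(C)C(C)(C)C)cc(OCc2ccccc2)cc1OCc1ccccc1
F8 | step 9 | [2,4-bis(benzyloxy)-6-(tert-butyldimethylsilyloxy)phenyl]methanol | OCc1c(O[Si](C)(C)C(C)(C)C)cc(OCc2ccccc2)cc1OCc1ccccc1
F9 | step 1 | apigenin triacetate | CC(=O)Oc1ccc(-c2cc(=O)c3c(OC(C)=O)cc(OC(C)=O)cc3o2)cc1
F10 | step 1 | 4',5-di-O-acetylapigenin | CC(=O)Oc1ccc(-c2cc(=O)c3c(OC(C)=O)cc(O)cc3o2)cc1
F11 | step 1 | 4',5-di-O-acetyl-7-O-(methoxymethyl)apigenin | CC(=O)Oc1ccc(-c2cc(=O)c3c(OC(C)=O)cc(OCOC)cc3o2)cc1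
F12 | step 7 | (E)-2-[4-(benzyloxy)phenyl]ethenylboronic acid pinacol ester | CC1(C)OB(/C=C/c2ccc(OCc3ccccc3)cc2)OC1(C)C
A1 | alternative 1 | (1E,3Z)-1-methoxy-3-(trimethylsilyloxy)-4-{5-(benzyloxy)-2-[4-(benzyloxy)phenyl]-7-(methoxymethoxy)-4-oxo-4H-chromen-8-yl}buta-1,3-diene | CO/C=C/C(O[Si](C)(C)C)=C/c1c(OCOC)cc(OCc2ccccc2)c2c(=O)cc(-c3ccc(OCc4ccccc4)cc3)oc12
A2 | alternative 1 | (2R,3S)-2-[4-(benzyloxy)phenyl]-3-{5-(benzyloxy)-2-[4-(benzyloxy)phenyl]-7-(methoxymethoxy)-4-oxo-4H-chromen-8-yl}-2,3-dihydro-4H-pyran-4-one | O=C1C=CO[C@@H](c2ccc(OCc3ccccc3)cc2)[C@@H]1c1c(OCOC)cc(OCc2ccccc2)c2c(=O)cc(-c3ccc(OCc4ccccc4)cc3)oc12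
A3 | alternative 2 | (2S,3R)-2-{7-(allyloxy)-5-(benzyloxy)-2-[4-(benzyloxy)phenyl]-4-oxo-4H-chromen-8-yl}-3-[3,5-bis(benzyloxy)phenoxy]-3-{4-[(benzyloxycarbonyl)oxy]phenyl}propanoic acid | c1c(OCc2ccccc2)cc(OCc2ccccc2)cc1O[C@@H](c1ccc(OC(=O)OCc2ccccc2)cc1)[C@@H](C(=O)O)c1c(OCC=C)cc(OCc2ccccc2)c2c(=O)cc(-c3ccc(OCc4ccccc4)cc3)oc12
A4 | alternative 2 | (2R,3S)-2,3-trans flavanone–flavone with 7''-O-allyl, 4'-O-benzyloxycarbonyl and benzyl ethers on O5, O7, O5'' and O4''' | O=C1c2c(OCc3ccccc3)cc(OCc3ccccc3)cc2O[C@@H](c2ccc(OC(=O)OCc3ccccc3)cc2)[C@@H]1c1c(OCC=C)cc(OCc2ccccc2)c2c(=O)cc(-c3ccc(OCc4ccccc4)cc3)oc12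
A5 | alternative 3 | (Z)-3-{3-acetoxy-5-(benzyloxy)-2-[(2R,3S)-5,7-bis(benzyloxy)-2-(4-benzyloxyphenyl)-4-oxochroman-3-yl]phenoxy}-3-[4-(benzyloxy)phenyl]prop-2-enoic acid | O=C1c2c(OCc3ccccc3)cc(OCc3ccccc3)cc2O[C@@H](c2ccc(OCc3ccccc3)cc2)[C@@H]1c1c(OC(C)=O)cc(OCc2ccccc2)cc1O/C(=C\C(=O)O)c1ccc(OCc2ccccc2)cc1
A6 | alternative 3 | (2R,3S)-2,3-trans flavanone–flavone 7''-acetate with benzyl ethers on O5, O7, O4', O5'' and O4''' | O=C1c2c(OCc3ccccc3)cc(OCc3ccccc3)cc2O[C@@H](c2ccc(OCc3ccccc3)cc2)[C@@H]1c1c(OC(C)=O)cc(OCc2ccccc2)c2c(=O)cc(-c3ccc(OCc4ccccc4)cc3)oc12
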